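**Analysis of the target**

The target 33 is a 5β-labdane: a cis-fused decalin (rings A and B, with H5 and the C10 methyl on the same face) carrying a spiro tetrahydrofuran (ring C: O9, C9, C11, C12, C13) and, spiro-fused to it at C13, a 2,3-dihydrofuran (ring D: C13, C14=C15, O, C16). It has six stereocentres. C5 and C10 define the cis ring fusion. At C9 the oxygen is α and C11 is β, cis to the C10 methyl. At C8 the acetate is α, cis to O9, and the methyl is β. At C7 the hydroxyl is β, trans to the C8 acetate. C13 is the remote spiro centre (13S, with C16 on the side of C10 across ring C). C8, C9 and C10 are three contiguous fully substituted carbons, and the C8 oxygen lies on the concave face of the folded bicycle. The cyclic enol ether is labile to acid and to electrophilic oxidants, and it is the contra-thermodynamic isomer of a 9-hydroxy furan, so acid catalysis cannot make it from the furan. The C6–C8 array is a β-acetoxy ketone and an α-ketol (base causes E1cB loss of acetate or ketol shift), and H5 becomes epimerisable once C6 is a ketone. The synthesis is hard because the ring B oxygenation needs acid, the side-chain redox adjustment needs hydride, and the enol ether tolerates neither, so the order of events is tightly constrained. The strategy rests on ring B: C5–C10 carry oxygen at C6 and C9 para to each other, a methyl on C8 next to the only unsubstituted carbon C7, and an angular methyl on C10 cis to H5. This is the pattern left by a Diels–Alder reaction on one double bond of 2,6-dimethyl-1,4-benzoquinone 3.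

**Retrosynthetic reasoning**

33 to 31. The C14=C15 enol ether is the last bond made. It is traced to the α-acetoxy ether 31 by loss of the C15 acetate together with a C14 proton. No skeletal bond is cut; the gain is that the acid-labile enol ether never meets an acidic or oxidising step. The forward reaction must ionise only the anomeric acetate and spare the tertiary C8 acetate, the ketol and H5.

31 to 27. The C8–O acetate bond is cut next. 31 comes from the 7β,8β-epoxy ketone 30 by anti opening at C8, and 30 from alkene 27 through epoxide 28 and alcohol 29. Cutting here takes both the C7 and the C8 oxygen from one alkene and gives their trans relation directly, with the C7 hydroxyl never needing protection. The forward steps must put the epoxide on the β face and deliver acetate to the tertiary carbon from the concave side.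

27 to 22. The C13–O9 bond of ring C is cut. Lactone 25 arises by conjugate addition of the C9 hydroxyl to butenolide 24, and 24 from furan 22 by oxidation. Direct cyclisation of the furan alcohol is uphill, whereas the route through the butenolide is downhill and leaves C15 at carbonyl and C16 at alcohol level, as ring D requires. Reduction of 25 to the lactol level (27) has to come before any ketone or acetate exists. The forward cyclisation has to set C13.

22 to 17. Ring A is simplified. The two C4 methyls are cut back to enone 17 (enolate alkylation to 19), and the C3 oxygen is removed by way of 20. The C3 carbonyl is the only handle for C4, and the quaternary C10 confines enolisation to C4.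

17 to 7 and 12. The C9–C11 bond is cut: the organometallic from iodide 12 (made from aldehyde 8) adds to the C9 ketone of 7, giving 15. This has to happen while the ring A carbonyl is still masked as a silyl enol ether and C6 is a protected carbinol. The forward addition must occur on the β face.

7 to 4. Protecting-group and redox changes only. The C6 carbonyl of 4 is reduced (5), which separates the two ring B carbonyls and removes the acidity of H5. The racemic alcohol is resolved (6) and protected (7).

4 to 3 and 2. The C1–C10 and C4–C5 bonds are cut together, giving quinone 3 and diene 2, which is one step from enone 1. This single step forms ring A, the cis ring fusion and all six carbons of ring B with the methyl, alkene and oxygen positions in place.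

**Alternatives that were turned down**

Alternative 1: The disconnection is the C12–C13 bond of ring C, taken back as a C12=C13 enol ether, with C16 arriving as the acyl part of an ester on O9. Forward, the tertiary benzyloxyacetate A1 (allyl on C9, C6 as a dioxolane) would be treated with a titanium alkylidene of the ethylidene type. This exchanges at the allyl terminus and then olefinates the ester carbonyl intramolecularly, closing ring C as the spiro 2,3-dihydrofuran A2.
- For: the closure is irreversible, needs no acid or base, and does not depend on the nucleophilicity of the congested C9 oxygen. On that point it is stronger than the reversible conjugate addition of step 14.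
- Against: A2 still lacks C14, C15, ring D and the C13 stereocentre. Converting its trisubstituted enol ether carbon into a fully substituted ether carbon needs a stereocontrolled C–C bond formation and then several steps to build the dihydrofuran. The enol ether the target contains is in ring D, not ring C. Acylating the doubly neopentyl C9 hydroxyl and using excess stoichiometric titanium next to a ketal are further burdens.
- Comparison: the plan is an endgame tactic and leaves the cis-decalin to another strategy. The chosen route makes the decalin in its first ring-forming step and brings C11–C16 in one furan unit. It gives up irreversibility at C13 and answers that by recycling the unwanted epimer.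

Alternative 2: The disconnection is the C5–C6 bond of ring B. Forward, the potassium alkoxide of the bicyclo[2.2.2]octenol A3 (a masked o-benzoquinone cycloadduct carrying a silylvinyl group on the carbinol carbon) would undergo anionic oxy-Cope rearrangement. C5–C6 forms while the cage bond between the future C3 and C8 breaks, releasing the cis-decalin A4.
- For: the cis ring fusion follows stereospecifically from the cage, as reliably as in the chosen cycloaddition. The C–C bond formation has no regiochemical ambiguity, which is stronger than a quinone cycloaddition that depends on thermal control. The C6 oxygen arrives masked as silicon and C8/C9 are differentiated.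
- Against: the oxidation pattern of A4 does not match ring B of 33. C8 is a ketone without the methyl, C7 is an unfunctionalised methylene, C6 needs a silicon-to-oxygen oxidation under electrophilic conditions, and C4 has one methyl and a C3=C4 alkene, so the second methyl costs a multistep sequence. The side chain must still be added to a C9 ketone between two fully substituted carbons.
- Comparison: reaching the substitution level of 22 would take clearly more steps. In 4 every ring B carbon already carries its final substituent or its direct precursor.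

Alternative 3: The disconnection is the C6–C7 bond. Forward, the methyl ketone enolate (C7) of the cis-fused γ-lactone A5 would attack the lactone carbonyl C6 in an intramolecular Claisen-type acylation. Ring B closes, the C9 alkoxide is released, and the 9-hydroxy-6,8-dione A6 results.
- For: the C9 carbinol, its side chain and its configuration relative to C5 and C10 are fixed by the lactone tether before ring B exists. That is stronger than the facial selectivity on which step 8 depends. The closure is driven by formation of the diketone enolate.
- Against: A6 is a 6,8-diketone, whereas the target needs methyl and acetoxy at C8 and hydroxyl at C7. Adding a methyl nucleophile to one carbonyl of an enolisable 1,3-diketone and then hydroxylating C7 next to a tertiary α-hydroxy ketone (open to retro-aldol and retro-Claisen cleavage) is long and uncertain. H5 is α to the C6 ketone under strongly basic conditions from the moment ring B forms, so the cis fusion is exposed to equilibration. A5, with two adjacent quaternary carbons, needs its own stereocontrolled synthesis.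
- Comparison: the chosen route has the C8 methyl from the start and keeps C6 as a carbinol, so H5 is not acidic, until step 18.

Key step: step 2

Remark on the chemistry: labdane (target) numbering is used for all decalin compounds; β is the face of the C10 methyl and α the opposite face; ξ marks the lactol-type carbon C15 or C16, whose configuration is mixed and is lost in step 20.

Remark on the chemistry: hydride attack on the convex β face in step 3 is assumed to give the 6α-alcohol; this centre is removed in step 18.

**Route**

Step 1
Reactants: 1 (E)-4-methoxybut-3-en-2-one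
Product: 2 (E)-1-methoxy-3-(tert-butyldimethylsilyloxy)buta-1,3-diene
Conditions: TBSOTf, Et3N, Et2O, −78 → 0 °C
Reagents that add atoms: tert-butyldimethylsilyl triflate, CC(C)(C)[Si](C)(C)OS(=O)(=O)C(F)(F)F
Why: O-silylation of the amine-generated enolate (soft enolisation) gives the 2-silyloxy diene with the (E)-enol ether unchanged; the tert-butyldimethylsilyl group is used in place of trimethylsilyl so that the enol ether survives steps 3 to 8.

Step 2
Reactants: 3 2,6-dimethyl-1,4-benzoquinone; 2 (E)-1-methoxy-3-(tert-butyldimethylsilyloxy)buta-1,3-diene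
Product: 4 racemic cis-fused cycloadduct 1α-methoxy-3-(tert-butyldimethylsilyloxy)-8,10β-dimethyl-5βH-octalin-2,7-diene-6,9-dione
Conditions: toluene, 60 °C, no Lewis acid
Reagents that add atoms: none
Why: Thermal, concerted but asynchronous normal-electron-demand Diels–Alder reaction (closest known type: cycloadditions of 1-alkoxy-3-silyloxybutadienes to methyl-substituted 1,4-benzoquinones), in which the bond from the diene CH2 terminus (largest HOMO coefficient) to C5 runs ahead of the bond from the methoxy-bearing terminus to C10. Ring A is closed as a six-membered ring in the suprafacial/suprafacial [4+2] mode, forming C1–C10 and C4–C5 together. C5 and C10 are fixed by the (Z)-geometry of the quinone double bond, so H5 and the C10 methyl are necessarily cis; C1 is fixed by the endo transition state (quinone carbonyls under the diene) and the (E)-enol ether, which put the methoxy group cis to C9 and trans to the C10 methyl. The step needs regioselectivity: the C9 carbonyl, flanked by both methyl-bearing carbons and not weakened by a β-methyl donor, is the stronger acceptor and makes the unsubstituted carbon (future C5) the electrophilic and less hindered terminus. No Lewis acid is used, because coordination to the unhindered C6 carbonyl would make the methyl-bearing carbon the electrophilic terminus and invert the orientation. The two faces of each quinone double bond are enantiotopic and equally reactive, so 4 is racemic, and the remaining C7=C8 bond is a poorer, more hindered dienophile, so a second addition is not expected. The absolute configuration is introduced by resolution in step 4.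

Step 3
Reactants: 4 racemic cycloadduct
Product: 5 racemic 6α-hydroxy-1α-methoxy-3-(tert-butyldimethylsilyloxy)-8,10β-dimethyl-5βH-octalin-2,7-dien-9-one
Conditions: NaBH4, CeCl3·7H2O, MeOH/CH2Cl2, −78 °C
Reagents that add atoms: none
Why: Luche 1,2-reduction: the C6 carbonyl, flanked by two CH carbons, is attacked while the C9 carbonyl is screened by the C8 methyl and the quaternary C10; hydride enters on the convex β face of the folded cis-bicycle and gives the 6α-alcohol, and with C6 sp3 the proton H5 is no longer acidic.

Step 4
Reactants: 5 racemic 6α-alcohol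
Product: 6 (6S)-enantiomer of 5
Conditions: Burkholderia cepacia lipase (immobilised), vinyl acetate, t-BuOMe, 35 °C, to about 55% conversion
Reagents that add atoms: none
Why: Lipase-catalysed kinetic resolution by acyl transfer: by the Kazlauskas rule (large substituent C5, medium substituent C7) the (6R)-alcohol is acetylated and the (6S)-alcohol 6, the enantiomer needed, remains and should be enantiopure once conversion passes one half.

Step 5
Reactants: 6 (6S)-alcohol
Product: 7 6α-O-benzyloxymethyl ether of 6
Conditions: BnOCH2Cl, i-Pr2NEt, Bu4NI (cat.), CH2Cl2, 0 → 40 °C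
Reagents that add atoms: benzyl chloromethyl ether, ClCOCc1ccccc1
Why: Alkylation with the reactive α-chloro ether under amine base; no alkoxide is formed, which avoids base-induced isomerisation of the γ-hydroxy enone, and the acetal-type ether tolerates every basic, reducing and oxidising step up to step 17.

Step 6
Reactants: 8 furan-3-carbaldehyde
Product: 11 2-(furan-3-yl)ethanol, via 3-vinylfuran 9 (not isolated), via B-[2-(furan-3-yl)ethyl]-9-borabicyclo[3.3.1]nonane 10 (not isolated)
Conditions: Ph3PCH3Br, n-BuLi, THF, 0 °C; then 9-BBN, THF, 0 °C → rt; then NaOH, H2O2, 0 °C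
Reagents that add atoms: methyltriphenylphosphonium bromide, C[P+](c1ccccc1)(c1ccccc1)c1ccccc1.[Br-]; hydrogen peroxide, OO
Why: Wittig methylenation, then anti-Markovnikov hydroboration–oxidation of the vinyl group by the bulky borane, which leaves the furan alone; the volatile alkene is carried on in solution.

Step 7
Reactants: 11 2-(furan-3-yl)ethanol
Product: 12 3-(2-iodoethyl)furan
Conditions: I2, PPh3, imidazole, CH2Cl2, 0 °C
Reagents that add atoms: iodine, [I][I]
Why: Appel-type iodination: the oxyphosphonium ion is displaced by iodide in an SN2 reaction at the primary carbon.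

Step 8
Reactants: 12 3-(2-iodoethyl)furan; 7 6α-O-benzyloxymethyl enone
Product: 15 9β-[2-(furan-3-yl)ethyl]-9α-hydroxy-6α-(benzyloxymethoxy)-1α-methoxy-3-(tert-butyldimethylsilyloxy)-8,10β-dimethyl-5βH-octalin-2,7-diene, via 2-(furan-3-yl)ethyllithium 13 (not isolated), via dichloro[2-(furan-3-yl)ethyl]cerium 14 (not isolated)
Conditions: 12, t-BuLi (2 equiv), Et2O, −78 °C; CeCl3, THF, −78 °C; then 7, −78 °C
Reagents that add atoms: none
Why: Iodine–lithium exchange, transmetalation to the weakly basic organocerium and 1,2-addition to the hindered enone carbonyl C9; attack is expected on the β face, anti to the axial C10–C1 bond of the half-chair that carries the C10 methyl equatorially (the α face lies inside the fold of ring A), which places C11 β and O9 α; the silyl enol ether keeps the ring A carbonyl masked.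

Step 9
Reactants: 15 tertiary alcohol
Product: 17 9β-[2-(furan-3-yl)ethyl]-9α-hydroxy-6α-(benzyloxymethoxy)-8,10β-dimethyl-5βH-octalin-1,7-dien-3-one, via 1α-methoxy 3-ketone 16 (not isolated)
Conditions: TBAF, AcOH, THF, 0 °C; then DBU, rt
Reagents that add atoms: none
Why: Buffered fluoride cleaves the silyl enol ether to the 3-ketone and DBU then removes methanol by E1cB elimination through the C2 enolate; the buffer and the amine base avoid the C9 alkoxide, which could fragment by a vinylogous retro-aldol reaction.

Step 10
Reactants: 17 ring A enone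
Product: 19 6α-(benzyloxymethoxy)-9α-hydroxy-15,16-epoxy-5β-labda-1,7,13(16),14-tetraen-3-one, via 4-monomethyl enone 18 (not isolated)
Conditions: LDA (2.2 equiv), THF, −78 °C, MeI; then LDA (1.5 equiv), −78 °C, MeI, DMPU, −78 → 0 °C
Reagents that add atoms: iodomethane, C[I]
Why: Two successive kinetic enolate alkylations at C4, the only enolisable position of the enone (C10 is quaternary, so no γ-deprotonation); the first equivalent of base turns the C9 hydroxyl into its lithium alkoxide, which is too hindered and aggregated to be methylated.

Step 11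
Reactants: 19 4,4-dimethyl enone
Product: 20 6α-(benzyloxymethoxy)-9α-hydroxy-15,16-epoxy-5β-labda-7,13(16),14-trien-3-one
Conditions: [(Ph3P)CuH]6 (0.5 equiv), benzene (wet), rt
Reagents that add atoms: none
Why: Conjugate reduction by the copper hydride cluster: hydride adds to C1 and the copper enolate is protonated; the isolated alkene, the furan and the benzyl-type ether are not touched.

Step 12
Reactants: 20 saturated 3-ketone
Product: 22 6α-(benzyloxymethoxy)-15,16-epoxy-5β-labda-7,13(16),14-trien-9α-ol, via C3 hydrazone 21 (not isolated)
Conditions: N2H4·H2O, KOH, diethylene glycol, 130 → 200 °C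
Reagents that add atoms: none
Why: Wolff–Kishner reduction under Huang–Minlon conditions, the standard deoxygenation of 4,4-dimethyl-3-ketones; the purely basic medium suits the tertiary allylic alcohol, the furan and the acetal-type ether.

Step 13
Reactants: 22 furan alcohol
Product: 24 6α-(benzyloxymethoxy)-9α-hydroxy-5β-labda-7,13-dien-15,16-olide, via 16-hydroxybutenolide 23 (not isolated)
Conditions: O2, hν, rose bengal (cat.), i-Pr2NEt, CH2Cl2, −78 °C; then NaBH4, EtOH, 0 °C; citric acid work-up
Reagents that add atoms: dioxygen, O=O
Why: [4+2] addition of singlet oxygen to the furan and amine-induced Kornblum–DeLaMare fragmentation of the endoperoxide by removal of the less hindered C15 proton give the 16-hydroxy-15,16-olide regioselectively; borohydride reduces its open aldehyde form and relactonisation leaves C15 as carbonyl and C16 as CH2O, the pattern ring D needs, while the hindered C7=C8 bond reacts far more slowly with singlet oxygen.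

Step 14
Reactants: 24 butenolide alcohol
Product: 25 (13S)-6α-(benzyloxymethoxy)-9α,13-epoxy-5β-labd-7-en-15,16-olide
Conditions: DBU (0.3 equiv), toluene, 60 °C
Reagents that add atoms: none
Why: Reversible intramolecular oxa-Michael addition (5-exo-trig) of the C9 hydroxyl to C13 closes ring C while C8 is still sp2 and the alcohol least hindered; C13 is set under equilibrium control, the (13S) epimer 25 is separated and material of the other C13 configuration is returned to the same conditions.

Step 15
Reactants: 25 spiro lactone
Product: 27 (13S)-15ξ-acetoxy-6α-(benzyloxymethoxy)-9α,13;15,16-diepoxy-5β-labd-7-ene, via diisobutylaluminium lactolate 26 (not isolated)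
Conditions: DIBAL-H, CH2Cl2, −78 °C; then pyridine, DMAP, Ac2O, −78 → 0 °C
Reagents that add atoms: acetic anhydride, CC(=O)OC(C)=O
Why: Reductive acetylation: the tetrahedral aluminium lactolate formed at −78 °C is acylated before it can collapse, which fixes C15 at the aldehyde oxidation level as an α-acetoxy ether that is stable to the oxidants and to the acetic acid used later.

Step 16
Reactants: 27 α-acetoxy ether
Product: 28 (13S)-15ξ-acetoxy-6α-(benzyloxymethoxy)-7β,8β;9α,13;15,16-triepoxy-5β-labdane
Conditions: mCPBA, NaHCO3, CH2Cl2, 0 °C
Reagents that add atoms: 3-chloroperoxybenzoic acid, OOC(=O)c1cccc(Cl)c1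
Why: Prilezhaev epoxidation of the only remaining alkene; the α face is closed by the 6α-alkoxy group, O9 and ring A, so the peracid delivers oxygen to the β face and sets C7 and C8.

Step 17
Reactants: 28 epoxide
Product: 29 (13S)-15ξ-acetoxy-7β,8β;9α,13;15,16-triepoxy-5β-labdan-6α-ol
Conditions: H2 (1 atm), Pd(OH)2/C, EtOAc, rt
Reagents that add atoms: none
Why: Hydrogenolysis of the benzyl C–O bond and loss of formaldehyde from the hemiacetal free the 6α-hydroxyl; no alkene or furan is left, the epoxide and the acetoxy ether are inert, and the base-free conditions avoid Payne migration of the epoxide.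

Step 18
Reactants: 29 epoxy alcohol
Product: 30 (13S)-15ξ-acetoxy-7β,8β;9α,13;15,16-triepoxy-5β-labdan-6-one
Conditions: Dess–Martin periodinane, NaHCO3, CH2Cl2, 0 °C → rt
Reagents that add atoms: none
Why: Buffered hypervalent-iodine oxidation of the secondary alcohol to the C6 ketone under neutral conditions, so that H5, now α to a carbonyl, is not epimerised.

Step 19
Reactants: 30 epoxy ketone
Product: 31 (13S)-8α,15ξ-diacetoxy-7β-hydroxy-9α,13;15,16-diepoxy-5β-labdan-6-one
Conditions: AcOH, H2SO4 (cat.), rt
Reagents that add atoms: acetic acid, CC(=O)O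
Why: Acid-catalysed opening of the α,β-epoxy ketone at the tertiary β-carbon C8 (the α-keto carbon C7 cannot carry positive charge) with anti attack of acetic acid from the α face gives the 8α-acetate and the 7β-alcohol; with C6 sp2 this is also the trans-diaxial (Fürst–Plattner) mode in the conformer with C1 axial, and exchange at the anomeric acetate is degenerate in this solvent.

Step 20
Reactants: 31 hydroxy diacetate
Product: 33 (13S)-8α-acetoxy-7β-hydroxy-9α,13;15,16-diepoxy-5β-labd-14-en-6-one, via 7-O-trimethylsilyl ether of the target 32 (not isolated)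
Conditions: TMSOTf, i-Pr2NEt, CH2Cl2, −78 → −30 °C; then TBAF, AcOH, THF, 0 °C
Reagents that add atoms: none
Why: The silyl triflate ionises only the anomeric acetate to the C15 oxocarbenium ion, from which the amine removes a C14 proton to give the 2,3-dihydrofuran (elimination of an α-acetoxy ether to an enol ether); the C7 hydroxyl is silylated in passing and freed by buffered fluoride, conditions under which the enol ether, the β-acetoxy ketone and H5 are stable.

**Compound list**

1 | (E)-4-methoxybut-3-en-2-one | CO/C=C/C(C)=O | starting material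
2 | (E)-1-methoxy-3-(tert-butyldimethylsilyloxy)buta-1,3-diene | CO/C=C/C(=C)O[Si](C)(C)C(C)(C)C | intermediate
3 | 2,6-dimethyl-1,4-benzoquinone | CC1=CC(=O)C=C(C)C1=O | starting material
4 | racemic cis-fused cycloadduct, 1α-methoxy-3-(tert-butyldimethylsilyloxy)-8,10β-dimethyl-5βH-octalin-2,7-diene-6,9-dione (the enantiomer drawn is the one carried on) | CC1=CC(=O)[C@@H]2CC(O[Si](C)(C)C(C)(C)C)=C[C@H](OC)[C@]2(C)C1=O | intermediate
5 | racemic 6α-hydroxy-1α-methoxy-3-(tert-butyldimethylsilyloxy)-8,10β-dimethyl-5βH-octalin-2,7-dien-9-one (the enantiomer drawn is the one carried on) | CC1=C[C@H](O)[C@@H]2CC(O[Si](C)(C)C(C)(C)C)=C[C@H](OC)[C@]2(C)C1=O | intermediate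
6 | (6S)-enantiomer of 5, single enantiomer | CC1=C[C@H](O)[C@@H]2CC(O[Si](C)(C)C(C)(C)C)=C[C@H](OC)[C@]2(C)C1=O | intermediate
7 | 6α-O-benzyloxymethyl ether of 6 | CC1=C[C@H](OCOCc3ccccc3)[C@@H]2CC(O[Si](C)(C)C(C)(C)C)=C[C@H](OC)[C@]2(C)C1=O | intermediate
8 | furan-3-carbaldehyde | O=Cc1ccoc1 | starting material
9 | 3-vinylfuran | C=Cc1ccoc1 | intermediate (not isolated)
10 | B-[2-(furan-3-yl)ethyl]-9-borabicyclo[3.3.1]nonane | C(Cc1ccoc1)B1C2CCCC1CCC2 | intermediate (not isolated)
11 | 2-(furan-3-yl)ethanol | OCCc1ccoc1 | intermediate
12 | 3-(2-iodoethyl)furan | [I]CCc1ccoc1 | intermediate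
13 | 2-(furan-3-yl)ethyllithium | [Li]CCc1ccoc1 | intermediate (not isolated)
14 | dichloro[2-(furan-3-yl)ethyl]cerium | Cl[Ce](Cl)CCc1ccoc1 | intermediate (not isolated)
15 | 9β-[2-(furan-3-yl)ethyl]-9α-hydroxy-6α-(benzyloxymethoxy)-1α-methoxy-3-(tert-butyldimethylsilyloxy)-8,10β-dimethyl-5βH-octalin-2,7-diene | CC1=C[C@H](OCOCc3ccccc3)[C@@H]2CC(O[Si](C)(C)C(C)(C)C)=C[C@H](OC)[C@]2(C)[C@@]1(O)CCc1ccoc1 | intermediate
16 | 1α-methoxy 3-ketone from desilylation of 15 | CC1=C[C@H](OCOCc3ccccc3)[C@@H]2CC(=O)C[C@H](OC)[C@]2(C)[C@@]1(O)CCc1ccoc1 | intermediate (not isolated)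
17 | 9β-[2-(furan-3-yl)ethyl]-9α-hydroxy-6α-(benzyloxymethoxy)-8,10β-dimethyl-5βH-octalin-1,7-dien-3-one | CC1=C[C@H](OCOCc3ccccc3)[C@@H]2CC(=O)C=C[C@]2(C)[C@@]1(O)CCc1ccoc1 | intermediate
18 | 4-monomethyl derivative of 17 (C4 epimers) | CC1=C[C@H](OCOCc3ccccc3)[C@@H]2C(C)C(=O)C=C[C@]2(C)[C@@]1(O)CCc1ccoc1 | intermediate (not isolated)
19 | 6α-(benzyloxymethoxy)-9α-hydroxy-15,16-epoxy-5β-labda-1,7,13(16),14-tetraen-3-one | CC1=C[C@H](OCOCc3ccccc3)[C@@H]2C(C)(C)C(=O)C=C[C@]2(C)[C@@]1(O)CCc1ccoc1 | intermediate
20 | 6α-(benzyloxymethoxy)-9α-hydroxy-15,16-epoxy-5β-labda-7,13(16),14-trien-3-one | CC1=C[C@H](OCOCc3ccccc3)[C@@H]2C(C)(C)C(=O)CC[C@]2(C)[C@@]1(O)CCc1ccoc1 | intermediate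
21 | C3 hydrazone of 20 | CC1=C[C@H](OCOCc3ccccc3)[C@@H]2C(C)(C)C(=NN)CC[C@]2(C)[C@@]1(O)CCc1ccoc1 | intermediate (not isolated)
22 | 6α-(benzyloxymethoxy)-15,16-epoxy-5β-labda-7,13(16),14-trien-9α-ol | CC1=C[C@H](OCOCc3ccccc3)[C@@H]2C(C)(C)CCC[C@]2(C)[C@@]1(O)CCc1ccoc1 | intermediate
23 | 6α-(benzyloxymethoxy)-9α,16ξ-dihydroxy-5β-labda-7,13-dien-15,16-olide | CC1=C[C@H](OCOCc3ccccc3)[C@@H]2C(C)(C)CCC[C@]2(C)[C@@]1(O)CCC1=CC(=O)OC1O | intermediate (not isolated)
24 | 6α-(benzyloxymethoxy)-9α-hydroxy-5β-labda-7,13-dien-15,16-olide | CC1=C[C@H](OCOCc3ccccc3)[C@@H]2C(C)(C)CCC[C@]2(C)[C@@]1(O)CCC1=CC(=O)OC1 | intermediate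
25 | (13S)-6α-(benzyloxymethoxy)-9α,13-epoxy-5β-labd-7-en-15,16-olide | CC1=C[C@H](OCOCc3ccccc3)[C@@H]2C(C)(C)CCC[C@]2(C)[C@@]12CC[C@@]1(CC(=O)OC1)O2 | intermediate
26 | O-diisobutylaluminium lactolate of 25 (15ξ) | CC1=C[C@H](OCOCc3ccccc3)[C@@H]2C(C)(C)CCC[C@]2(C)[C@@]12CC[C@@]1(CC(O[Al](CC(C)C)CC(C)C)OC1)O2 | intermediate (not isolated)
27 | (13S)-15ξ-acetoxy-6α-(benzyloxymethoxy)-9α,13;15,16-diepoxy-5β-labd-7-ene | CC1=C[C@H](OCOCc3ccccc3)[C@@H]2C(C)(C)CCC[C@]2(C)[C@@]12CC[C@@]1(CC(OC(C)=O)OC1)O2 | intermediate
28 | (13S)-15ξ-acetoxy-6α-(benzyloxymethoxy)-7β,8β;9α,13;15,16-triepoxy-5β-labdane | C[C@@]12O[C@H]2[C@H](OCOCc6ccccc6)[C@@H]3C(C)(C)CCC[C@]3(C)[C@@]14CC[C@@]5(CC(OC(C)=O)OC5)O4 | intermediate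
29 | (13S)-15ξ-acetoxy-7β,8β;9α,13;15,16-triepoxy-5β-labdan-6α-ol | C[C@@]12O[C@H]2[C@H](O)[C@@H]3C(C)(C)CCC[C@]3(C)[C@@]14CC[C@@]5(CC(OC(C)=O)OC5)O4 | intermediate
30 | (13S)-15ξ-acetoxy-7β,8β;9α,13;15,16-triepoxy-5β-labdan-6-one | C[C@@]12O[C@H]2C(=O)[C@@H]3C(C)(C)CCC[C@]3(C)[C@@]14CC[C@@]5(CC(OC(C)=O)OC5)O4 | intermediate
31 | (13S)-8α,15ξ-diacetoxy-7β-hydroxy-9α,13;15,16-diepoxy-5β-labdan-6-one | CC(=O)O[C@]1(C)[C@@H](O)C(=O)[C@@H]2C(C)(C)CCC[C@]2(C)[C@@]12CC[C@@]1(CC(OC(C)=O)OC1)O2 | intermediate
32 | 7-O-trimethylsilyl ether of 33 | CC(=O)O[C@]1(C)[C@@H](O[Si](C)(C)C)C(=O)[C@@H]2C(C)(C)CCC[C@]2(C)[C@@]12CC[C@@]1(C=COC1)O2 | intermediate (not isolated)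
33 | (13S)-8α-acetoxy-7β-hydroxy-9α,13;15,16-diepoxy-5β-labd-14-en-6-one (CNP0275274.1) | CC(=O)O[C@]1(C)[C@@H](O)C(=O)[C@@H]2C(C)(C)CCC[C@]2(C)[C@@]12CC[C@@]1(C=COC1)O2 | target

**Step count and risks**

Total step count: 20. Longest linear sequence: 18 steps (steps 1–5 and 8–20); steps 6 and 7 make iodide 12.

Steps least certain to work:

Step 2 (key step). The likely failure is loss of regiocontrol (the diene CH2 terminus bonding to the methyl-bearing carbon), or a cycloaddition at the methyl-substituted double bond so slow that the diene decomposes first. Fallback: mask the C6 carbonyl before the cycloaddition, so that only the C9 carbonyl can activate the dienophile and Lewis acid (Et2AlCl) or high pressure may be used without changing the orientation. Diene 2 is combined with 4,4-dimethoxy-2,6-dimethylcyclohexa-2,5-dien-1-one F1 (from PhI(OAc)2 oxidation of 4-methoxy-2,6-dimethylphenol in methanol) to give the racemic 6,6-dimethoxy cycloadduct F2, whose ketal is hydrolysed on wet silica with oxalic acid. The fallback sets out from 2 and returns at 4.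

Step 4. The likely failure is poor enantiomer discrimination or very slow acyl transfer, because the hydroxyl lies on the concave face. Fallback: classical resolution through diastereomeric esters. Racemic 5 is esterified with (S)-2-methoxy-2-phenylacetic acid (EDC, DMAP), the diastereomers are separated by chromatography or crystallisation, and the (S)-2-methoxy-2-phenylacetate of the (6S)-alcohol F3 is cleaved with K2CO3 in methanol at 0 °C. It sets out from 5 and returns at 6.

Step 8. The likely failure is poor facial selectivity at C9: the 6α-alkoxy group may bias ring B toward the half-chair with the C10 methyl axial, which screens the β face. Fallback: add the side chain while ring B is still the flat enedione, where only the convex β face is open. Racemic 4 is treated with Ti(NEt2)4, which adds reversibly to the less hindered C6 carbonyl and masks it in situ. Organocerium 14 then adds to C9 and aqueous work-up returns the C6 ketone as the racemic 9α-hydroxy-9β-furylethyl 6-ketone F4. Luche reduction gives the racemic 6α,9α-diol F5, which is resolved with the same lipase and alkylated with benzyl chloromethyl ether and i-Pr2NEt at the secondary hydroxyl. It sets out from 4 and returns at 15.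

Step 14. The likely failure is lack of stereocontrol at C13 (the two arms of the lactone are nearly isosteric) or an equilibrium that leaves much open butenolide. Fallback: let a stereocentre next to C13 decide the face.
- Hydroxybutenolide 23 is acetalised with (−)-menthol (CSA cat.) to the 16-menthyloxybutenolide F6. The C16 epimer wanted is the one whose alkoxy group shields the face opposite to that O9 must reach; the other epimer is equilibrated under the same acid.
- DBU then gives the spiro adduct F7 by addition anti to the menthyloxy group.
- Aqueous acid hydrolysis to the 16-hydroxy lactone F8 and NaBH4 reduction of its open aldehyde form complete the sequence.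

It sets out from 23 and returns at 25.

Step 19. The likely failure is ionisation at C8 followed by a 1,2-shift (of the C6 acyl carbon, or of a C9 substituent to give an O9-stabilised cation) outrunning capture by acetic acid, under the strong acid the deactivated keto epoxide needs. Fallback: open the more basic, non-conjugated epoxide first and oxidise afterwards.
- 28 is opened in buffered acetic acid (AcOH, NaOAc, 40 °C) to the 7β-hydroxy 8α-acetate F9.
- The C7 hydroxyl is protected (TESCl, imidazole, DMAP) as the triethylsilyl ether F10.
- Hydrogenolysis (H2, Pd(OH)2/C) gives the 6α-alcohol F11, and Dess–Martin oxidation gives the ketone F12.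
- The conditions of step 20 (TMSOTf, i-Pr2NEt) give the 7-O-triethylsilyl enol ether F13, and the buffered fluoride of that step removes the silyl group.

It sets out from 28 and returns at 33.

Step 20. The likely failure is silylation and enolisation of the C6 ketone competing with ionisation of the anomeric acetate, with loss of configuration at C5 or elimination of the C8 acetate. Fallback: a two-stage dehydration that uses no Lewis acid. The anomeric acetate of 31 alone is cleaved with Bu3SnOMe to the lactol F14. This is converted with MsCl and Et3N at −40 → 0 °C, through the anomeric mesylate F15, into the enol ether. It sets out from 31 and returns at 33.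

**Further compounds**

F1 | step 2 | 4,4-dimethoxy-2,6-dimethylcyclohexa-2,5-dien-1-one | COC1(OC)C=C(C)C(=O)C(C)=C1
F2 | step 2 | racemic 6,6-dimethoxy analogue of 4 (enantiomer drawn as for 4) | CC1=CC(OC)(OC)[C@@H]2CC(O[Si](C)(C)C(C)(C)C)=C[C@H](OC)[C@]2(C)C1=O
F3 | step 4 | (S)-2-methoxy-2-phenylacetate of 6 | CC1=C[C@H](OC(=O)[C@@H](OC)c3ccccc3)[C@@H]2CC(O[Si](C)(C)C(C)(C)C)=C[C@H](OC)[C@]2(C)C1=O
F4 | step 8 | racemic 9β-[2-(furan-3-yl)ethyl]-9α-hydroxy-1α-methoxy-3-(tert-butyldimethylsilyloxy)-8,10β-dimethyl-5βH-octalin-2,7-dien-6-one (enantiomer drawn is the one carried on) | CC1=CC(=O)[C@@H]2CC(O[Si](C)(C)C(C)(C)C)=C[C@H](OC)[C@]2(C)[C@@]1(O)CCc1ccoc1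
F5 | step 8 | 6α,9α-diol from F4, racemic and then resolved | CC1=C[C@H](O)[C@@H]2CC(O[Si](C)(C)C(C)(C)C)=C[C@H](OC)[C@]2(C)[C@@]1(O)CCc1ccoc1
F6 | step 14 | 16-[(−)-menthyloxy] derivative of butenolide 24 | CC1=C[C@H](OCOCc3ccccc3)[C@@H]2C(C)(C)CCC[C@]2(C)[C@@]1(O)CCC1=CC(=O)O[C@@H]1O[C@@H]1C[C@H](C)CC[C@H]1C(C)C
F7 | step 14 | 16-[(−)-menthyloxy] derivative of spiro lactone 25 | CC1=C[C@H](OCOCc3ccccc3)[C@@H]2C(C)(C)CCC[C@]2(C)[C@@]12CC[C@@]1(CC(=O)O[C@@H]1O[C@@H]1C[C@H](C)CC[C@H]1C(C)C)O2
F8 | step 14 | 16ξ-hydroxy derivative of spiro lactone 25 | CC1=C[C@H](OCOCc3ccccc3)[C@@H]2C(C)(C)CCC[C@]2(C)[C@@]12CC[C@@]1(CC(=O)OC1O)O2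
F9 | step 19 | (13S)-8α,15ξ-diacetoxy-6α-(benzyloxymethoxy)-9α,13;15,16-diepoxy-5β-labdan-7β-ol | CC(=O)O[C@]1(C)[C@@H](O)[C@H](OCOCc3ccccc3)[C@@H]2C(C)(C)CCC[C@]2(C)[C@@]12CC[C@@]1(CC(OC(C)=O)OC1)O2
F10 | step 19 | 7-O-triethylsilyl ether of F9 | CC(=O)O[C@]1(C)[C@@H](O[Si](CC)(CC)CC)[C@H](OCOCc3ccccc3)[C@@H]2C(C)(C)CCC[C@]2(C)[C@@]12CC[C@@]1(CC(OC(C)=O)OC1)O2
F11 | step 19 | 6α-alcohol from F10 | CC(=O)O[C@]1(C)[C@@H](O[Si](CC)(CC)CC)[C@H](O)[C@@H]2C(C)(C)CCC[C@]2(C)[C@@]12CC[C@@]1(CC(OC(C)=O)OC1)O2
F12 | step 19 | 7-O-triethylsilyl ether of 31 | CC(=O)O[C@]1(C)[C@@H](O[Si](CC)(CC)CC)C(=O)[C@@H]2C(C)(C)CCC[C@]2(C)[C@@]12CC[C@@]1(CC(OC(C)=O)OC1)O2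
F13 | step 19 | 7-O-triethylsilyl ether of 33 | CC(=O)O[C@]1(C)[C@@H](O[Si](CC)(CC)CC)C(=O)[C@@H]2C(C)(C)CCC[C@]2(C)[C@@]12CC[C@@]1(C=COC1)O2
F14 | step 20 | (13S)-8α-acetoxy-7β,15ξ-dihydroxy-9α,13;15,16-diepoxy-5β-labdan-6-one | CC(=O)O[C@]1(C)[C@@H](O)C(=O)[C@@H]2C(C)(C)CCC[C@]2(C)[C@@]12CC[C@@]1(CC(O)OC1)O2
F15 | step 20 | 15-O-methanesulfonate of F14 | CC(=O)O[C@]1(C)[C@@H](O)C(=O)[C@@H]2C(C)(C)CCC[C@]2(C)[C@@]12CC[C@@]1(CC(OS(C)(=O)=O)OC1)O2
A1 | alternative 1 | C9 benzyloxyacetate of the 9β-allyl 6,6-ethylenedioxy cis-decalin | CC1=CC2(OCCO2)[C@@H]3C(C)(C)CCC[C@]3(C)[C@@]1(OC(=O)COCc1ccccc1)CC=C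
A2 | alternative 1 | spiro 2,3-dihydrofuran (ring C with C12=C13) carrying the benzyloxymethyl C16 arm | CC1=CC2(OCCO2)[C@@H]3C(C)(C)CCC[C@]3(C)[C@@]14CC=C(COCc5ccccc5)O4
A3 | alternative 2 | 2-[(E)-2-(dimethylphenylsilyl)ethenyl]-3,3-dimethoxy-4,6-dimethylbicyclo[2.2.2]oct-5-en-2-ol | O[C@]1(/C=C/[Si](C)(C)c2ccccc2)[C@@H]2CC[C@@](C)(C=C2C)C1(OC)OC
A4 | alternative 2 | cis-fused 6-(dimethylphenylsilyl)-9,9-dimethoxy-4,10-dimethyloctal-3-en-8-one (target numbering) | O=C1C[C@H]([Si](C)(C)c3ccccc3)[C@@H]2C(C)=CCC[C@]2(C)C1(OC)OC
A5 | alternative 3 | cis-fused γ-lactone (C6 carbonyl to O9) carrying the C9 acetyl and 2-(furan-3-yl)ethyl groups | CC(=O)[C@@]1(CCc2ccoc2)OC(=O)[C@@H]2C(C)(C)CCC[C@]12C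
A6 | alternative 3 | cis-fused 9-hydroxy-9-[2-(furan-3-yl)ethyl]decalin-6,8-dione | O=C1CC(=O)[C@@H]2C(C)(C)CCC[C@]2(C)[C@@]1(O)CCc1ccoc1
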